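**Plan**

- Feature: in the six-membered carbocycle, the methyl-bearing lactone carbon (C-c) and the CHBr carbon (C-d) are 1,4-related with O and Br on one face, and the neighbouring pair C-a (carboxyl-bearing fusion carbon) / C-b (fusion CH) is cis. This is the imprint of a 2-methylfuran cycloadduct (7-oxanorbornane) on a cyclopentenone ester.
- Cuts, in retrosynthetic order: acetate; the C-f–CH2 bond (tertiary carbinol from a bromocyclohexanone and a primary iodide); C-d–Br; the lactone C-c–O bond (from oxygen bridge plus ester); the CH2 arm on C-e (from the ring ketone); finally C-a–C-d and C-b–C-c by [4+2].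
- Forward: the cycloaddition builds the oxygen-bridged cyclohexene on the cyclopentenone; hydrogenation; ketone to CH2Br arm; bridge to lactone; OH to Br at C-d; the bromodimethylcyclohexanone (bromonium cyclisation of a keto ester from 6-methylhept-5-en-2-one, resolved) is joined by a samarium Barbier reaction; acetylation.
- Stereochemistry: C-a, C-b, C-c, C-d come from the cycloaddition (absolute sense from the catalyst); C-e from convex-face hydroboration; the C-d bromide from oxidation, equatorial hydride delivery and SN2 inversion; C-g from resolution; C-f from equatorial attack on the ring ketone.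

Key step: step 1

Labels: C-a quaternary fusion carbon bearing the carboxyl; C-b ring-fusion CH; C-c methyl-bearing lactone carbon; C-d CHBr of the core; C-e cyclopentane CH carrying the CH2 link; C-f acetoxy carbon; C-g CHBr of the dimethylcyclohexane.

Assumption: the (R)-configured oxazaborolidinium catalyst is taken to expose the enone face that leads to 3, by analogy with the sense known for acrylates and 2-cycloalkenones; the antipodal catalyst is used if the sense proves opposite.

Remark: in the target the cyclopentane is cis-fused to the six-membered carbocycle and therefore trans to the lactone ring across the C-a–C-b bond. The cycloaddition installs this strained relation kinetically, so the ring ketone is removed before the lactone is closed and C-b is never enolisable afterwards.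

Remark: the tertiary acetate is made by ketone addition and not by bromonium cyclisation with water capture, because anti addition in a chair would place the oxygen equatorial (trans to Br), whereas the target has it axial (cis to Br).

**Route**

Step 1
Reactants: 1 2-methylfuran; 2 methyl 3-oxocyclopent-1-ene-1-carboxylate
Product: 3 methyl 7-methyl-5-oxo-10-oxatricyclo[5.2.1.0(2,6)]dec-8-ene-2-carboxylate (cyclopentanone endo, ester exo and syn to the oxygen bridge)
Conditions: (R)-o-tolyl-CBS oxazaborolidine (20 mol %), Tf2NH (18 mol %), 1 (5 equiv), CH2Cl2, −78 → −45 °C; cold silica filtration, used at once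
Reagents that add atoms: none
Why: The protonated oxazaborolidine binds the ring ketone of 2, so the ester-bearing β-carbon becomes the electrophilic terminus and pairs with the nucleophilic unsubstituted α-carbon of 1 in a concerted, asynchronous [π4s+π2s] cycloaddition, the closest known reaction type being the cationic-oxazaborolidine-catalysed Diels–Alder reaction of furans and of 2-cycloalkenones. Both new rings, the cyclohexene (C-a, C-d, two alkene carbons, C-c, C-b) and the oxolane made of the furan oxygen with C-d, C-a, C-b and C-c, close together through the C-a–C-d and C-b–C-c bonds in this suprafacial–suprafacial mode. C-a and C-b become cis because the ring alkene adds suprafacially, and C-c and C-d are tied syn by the oxygen bridge. The relation between the two pairs is set by the transition state with the Lewis-acid-bound ketone endo, which leaves the ester exo and syn to the bridge, and the absolute sense comes from the catalyst shielding one face of the bound enone. The step needs regioselectivity (secured by ketone polarisation of the dienophile and the free α-position of the furan), endo selectivity (kinetic control at low temperature) and cycloaddition in preference to Friedel–Crafts conjugate addition (low temperature, short contact, immediate hydrogenation).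

Step 2
Reactants: 3 cycloadduct
Product: 4 methyl 7-methyl-5-oxo-10-oxatricyclo[5.2.1.0(2,6)]decane-2-carboxylate
Conditions: H2 (1 atm), 5 % Pd/C, EtOAc, 0 °C
Reagents that add atoms: none
Why: Heterogeneous syn hydrogenation of the strained bicyclic alkene from its exposed face should be fast at 0 °C and removes the cycloreversion and rearomatisation channels of the adduct, while no stereocentre is created and ketone and ester are untouched.

Step 3
Reactants: 4 keto ester
Product: 5 methyl 7-methyl-5-methylidene-10-oxatricyclo[5.2.1.0(2,6)]decane-2-carboxylate
Conditions: Zn, CH2Br2, TiCl4 (Lombardo reagent), THF–CH2Cl2, 0 °C → rt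
Reagents that add atoms: dibromomethane, BrCBr
Why: Takai–Lombardo methylenation, in which the non-basic gem-dizinc/titanium reagent adds to the cyclopentanone without enolising it, so the β-oxygen bridge is not eliminated, C-b is not touched and the hindered ester does not react.

Step 4
Reactants: 5 exocyclic alkene
Product: 7 methyl 5-(hydroxymethyl)-7-methyl-10-oxatricyclo[5.2.1.0(2,6)]decane-2-carboxylate (C-e hydrogen cis to the C-b hydrogen and the ester; CH2OH on the concave face), via B-alkyl-9-BBN adduct 6 (not isolated)
Conditions: 9-BBN, THF, 0 °C → rt; then NaOH, H2O2, 0 °C
Reagents that add atoms: hydrogen peroxide, OO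
Why: Anti-Markovnikov hydroboration–oxidation, in which the bulky borane should reach the exocyclic alkene from the convex face of the endo-fused cyclopentane (the face of the C-b hydrogen and the ester), so hydrogen is delivered to C-e on that face and the CH2OH arm ends up on the concave face, cis to C-c, as the target requires.

Step 5
Reactants: 7 primary alcohol
Product: 8 methyl 5-(bromomethyl)-7-methyl-10-oxatricyclo[5.2.1.0(2,6)]decane-2-carboxylate
Conditions: CBr4, PPh3, CH2Cl2, 0 °C
Reagents that add atoms: carbon tetrabromide, BrC(Br)(Br)Br
Why: Appel bromination of the unhindered primary alcohol, needed because a free hydroxymethyl group would trap the C-c cation of step 6 as a cyclic ether, and the bromide later becomes the handle for fragment coupling.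

Step 6
Reactants: 8 bromomethyl ester
Product: 9 hydroxy lactone (γ-lactone from the C-a carboxyl to C-c, 6-oxabicyclo[3.2.1]octan-7-one core with the cyclopentane cis-fused at C-a–C-b; equatorial OH on C-d on the lactone face; CH2Br on C-e)
Conditions: BBr3 (2.5 equiv), CH2Cl2, −78 → −20 °C; aq. NaHCO3
Reagents that add atoms: none
Why: Lewis-acid ether cleavage with neighbouring-group participation (dealkylative lactonisation), in which boron binds the bridge oxygen, the tertiary C-c–O bond ionises, the ester carbonyl held on the same face captures C-c and bromide removes the O-methyl group, so the oxygen stays on C-d with its configuration and the lactone can only form on the face the bridge vacated.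

Step 7
Reactants: 9 hydroxy lactone
Product: 10 keto lactone (ketone at C-d)
Conditions: Dess–Martin periodinane, NaHCO3, CH2Cl2, rt
Reagents that add atoms: none
Why: Dess–Martin oxidation of the secondary alcohol under buffered, non-basic conditions, the new ketone being flanked by the quaternary C-a and a CH2 group so that no stereocentre is at risk.

Step 8
Reactants: 10 keto lactone
Product: 11 epimeric hydroxy lactone (axial OH on C-d, anti to the lactone bridge)
Conditions: L-Selectride, THF, −78 °C
Reagents that add atoms: none
Why: Ketone reduction with a bulky trialkylborohydride, in which axial approach is blocked by the syn-axial cyclopentane carbon on C-b, so hydride should enter along the equatorial trajectory from the lactone face and give the axial alcohol, the C-d epimer of 9.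

Step 9
Reactants: 11 axial alcohol
Product: 13 dibromo lactone (equatorial Br on C-d on the lactone face; CH2Br on C-e), via axial triflate 12 (not isolated)
Conditions: Tf2O, pyridine, CH2Cl2, −30 → 0 °C; then Bu4NBr, toluene, rt → 40 °C
Reagents that add atoms: tetrabutylammonium bromide, CCCC[N+](CCCC)(CCCC)CCCC.[Br-]
Why: Triflation followed by SN2 displacement with bromide, in which attack anti to the axial leaving group inverts C-d to the equatorial bromide on the lactone face, while the acyl group on the neighbouring quaternary carbon disfavours ionisation and Wagner–Meerwein shifts.

Step 10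
Reactants: 13 dibromo lactone
Product: 14 iodomethyl bromo lactone
Conditions: NaI, acetone, reflux
Reagents that add atoms: sodium iodide, [Na+].[I-]
Why: Finkelstein exchange, in which only the primary bromide undergoes SN2 with iodide, the neopentyl secondary bromide and the lactone being inert under these conditions.

Step 11
Reactants: 15 6-methylhept-5-en-2-one
Product: 16 allyl 7-methyl-3-oxooct-6-enoate
Conditions: NaH, diallyl carbonate, THF, reflux
Reagents that add atoms: diallyl carbonate, C=CCOC(=O)OCC=C
Why: Crossed Claisen condensation (carboxylation) of the methyl ketone at its methyl group, driven by formation of the stabilised β-keto ester enolate.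

Step 12
Reactants: 16 allyl keto ester
Product: 17 allyl 3-bromo-2,2-dimethyl-6-oxocyclohexane-1-carboxylate (racemic)
Conditions: BDSB (Et2SBr·SbCl5Br), MeNO2, −25 °C
Reagents that add atoms: bromodiethylsulfonium bromopentachloroantimonate, CC[S+](Br)CC.Cl[Sb-](Cl)(Cl)(Cl)(Cl)Br
Why: Bromonium-induced cation–olefin cyclisation, in which the bromonium ion forms at the electron-rich trisubstituted alkene and is opened at its tertiary end, anti to bromine, by the enol carbon of the β-keto ester through a chair (6-endo closure), giving the neopentyl secondary bromide that substitution chemistry reaches poorly.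

Step 13
Reactants: 17 bromo keto ester
Product: 18 4-bromo-3,3-dimethylcyclohexanone (racemic)
Conditions: Pd(PPh3)4 (2 mol %), morpholine, THF, rt
Reagents that add atoms: none
Why: Palladium(0)-catalysed deallylation (Tsuji–Trost, morpholine as allyl acceptor) followed by spontaneous decarboxylation of the β-keto acid, under neutral conditions at room temperature that leave the secondary bromide alone.

Step 14
Reactants: 18 racemic bromo ketone
Product: 19 (R)-4-bromo-3,3-dimethylcyclohexanone
Conditions: preparative SFC, cellulose tris(3,5-dimethylphenylcarbamate) phase, CO2–i-PrOH
Reagents that add atoms: none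
Why: Resolution by chromatography on a chiral stationary phase fixes the configuration of C-g, and the heavy atom allows the enantiomers to be assigned by anomalous-dispersion X-ray analysis of a crystalline derivative.

Step 15
Reactants: 14 iodomethyl bromo lactone; 19 (R)-4-bromo-3,3-dimethylcyclohexanone (1.5 equiv)
Product: 20 tertiary alcohol (desacetyl target; OH axial on C-f and cis to the equatorial Br on C-g)
Conditions: SmI2 (2.5 equiv), NiI2 (2 mol %), THF, 0 °C
Reagents that add atoms: none
Why: Samarium Barbier reaction, in which the primary iodide is reduced in preference to the hindered secondary bromides and the lactone, and the alkylsamarium should add along the equatorial trajectory because the axial methyl of the gem-dimethyl group blocks axial approach, making the new C–C bond equatorial and the hydroxyl at C-f axial.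

Step 16
Reactants: 20 tertiary alcohol
Product: 21 target acetate
Conditions: Ac2O, Sc(OTf)3 (2 mol %), MeCN, −20 °C
Reagents that add atoms: acetic anhydride, CC(=O)OC(C)=O
Why: Lewis-acid-catalysed acylation, a method suited to hindered tertiary alcohols, run cold to avoid ionisation of the tertiary centre and changing no stereocentre.

**Compound list**

1 | 2-methylfuran | Cc1ccco1 | starting material
2 | methyl 3-oxocyclopent-1-ene-1-carboxylate | COC(=O)C1=CC(=O)CC1 | starting material
3 | methyl 7-methyl-5-oxo-10-oxatricyclo[5.2.1.0(2,6)]dec-8-ene-2-carboxylate (ketone ring endo, ester exo) | COC(=O)[C@@]12CCC(=O)[C@@H]1[C@]1(C)C=C[C@H]2O1 | intermediate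
4 | methyl 7-methyl-5-oxo-10-oxatricyclo[5.2.1.0(2,6)]decane-2-carboxylate | COC(=O)[C@@]12CCC(=O)[C@@H]1[C@]1(C)CC[C@H]2O1 | intermediate
5 | methyl 7-methyl-5-methylidene-10-oxatricyclo[5.2.1.0(2,6)]decane-2-carboxylate | COC(=O)[C@@]12CCC(=C)[C@@H]1[C@]1(C)CC[C@H]2O1 | intermediate
6 | B-alkyl-9-borabicyclo[3.3.1]nonane adduct of 5 (boron on the new CH2) | COC(=O)[C@@]12CC[C@H](CB3C4CCCC3CCC4)[C@@H]1[C@]1(C)CC[C@H]2O1 | intermediate
7 | methyl 5-(hydroxymethyl)-7-methyl-10-oxatricyclo[5.2.1.0(2,6)]decane-2-carboxylate | COC(=O)[C@@]12CC[C@H](CO)[C@@H]1[C@]1(C)CC[C@H]2O1 | intermediate
8 | methyl 5-(bromomethyl)-7-methyl-10-oxatricyclo[5.2.1.0(2,6)]decane-2-carboxylate | COC(=O)[C@@]12CC[C@H](CBr)[C@@H]1[C@]1(C)CC[C@H]2O1 | intermediate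
9 | bromomethyl hydroxy lactone (C-a carboxyl lactonised onto C-c; equatorial OH at C-d syn to the lactone) | BrC[C@H]1CC[C@@]23C(=O)O[C@@](C)(CC[C@H]2O)[C@@H]13 | intermediate
10 | bromomethyl keto lactone (C-d ketone) | BrC[C@H]1CC[C@@]23C(=O)O[C@@](C)(CCC2=O)[C@@H]13 | intermediate
11 | bromomethyl hydroxy lactone, C-d epimer of 9 (axial OH) | BrC[C@H]1CC[C@@]23C(=O)O[C@@](C)(CC[C@@H]2O)[C@@H]13 | intermediate
12 | axial C-d triflate of 11 | BrC[C@H]1CC[C@@]23C(=O)O[C@@](C)(CC[C@@H]2OS(=O)(=O)C(F)(F)F)[C@@H]13 | intermediate
13 | dibromo lactone (equatorial Br at C-d, CH2Br at C-e) | BrC[C@H]1CC[C@@]23C(=O)O[C@@](C)(CC[C@H]2Br)[C@@H]13 | intermediate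
14 | iodomethyl bromo lactone | IC[C@H]1CC[C@@]23C(=O)O[C@@](C)(CC[C@H]2Br)[C@@H]13 | intermediate
15 | 6-methylhept-5-en-2-one | CC(=O)CCC=C(C)C | starting material
16 | allyl 7-methyl-3-oxooct-6-enoate | C=CCOC(=O)CC(=O)CCC=C(C)C | intermediate
17 | allyl 3-bromo-2,2-dimethyl-6-oxocyclohexane-1-carboxylate (racemic, mixture at C-1) | C=CCOC(=O)C1C(=O)CCC(Br)C1(C)C | intermediate
18 | 4-bromo-3,3-dimethylcyclohexanone (racemic) | O=C1CCC(Br)C(C)(C)C1 | intermediate
19 | (R)-4-bromo-3,3-dimethylcyclohexanone | O=C1CC[C@@H](Br)C(C)(C)C1 | intermediate
20 | tertiary alcohol, desacetyl target | O[C@@]1(C[C@H]2CC[C@@]34C(=O)O[C@@](C)(CC[C@H]3Br)[C@@H]24)CC[C@@H](Br)C(C)(C)C1 | intermediate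
21 | target acetate (CNP0133010.1) | CC(=O)O[C@@]1(C[C@H]2CC[C@@]34C(=O)O[C@@](C)(CC[C@H]3Br)[C@@H]24)CC[C@@H](Br)C(C)(C)C1 | target

**Step count and risks**

Total: 16 steps. Longest linear sequence: 12 steps (steps 1–10, 15, 16); steps 11–14 form the side branch.

Step 6 (most likely to fail). Closing the lactone forces the cyclopentane trans to the lactone ring across the C-a–C-b bond, so the tertiary cation may instead re-close to the ether or eliminate; elimination toward C-b followed by re-addition of HBr would erode the ring-fusion configuration. Fallback, setting out from 8: the capture is changed from dealkylative to direct. The ester is demethylated with Me3SnOH (1,2-dichloroethane, 80 °C) to the carboxylic acid F1. The acid is then isomerised with catalytic TfOH in hexafluoroisopropanol at 0 °C, where the free carboxyl takes C-c and no bromide or hydrogen bromide is present to re-add to stray alkenes. This returns to the route at 9.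

Step 9. Substitution at the neopentyl secondary centre may be outrun by E2 loss of the axial triflate (toward the adjacent CH2), or may not occur at all. Fallback, setting out from 9 and bypassing 10–12: the equatorial alcohol is acylated with oxalyl chloride (Et2O, 0 °C, then water) to the hydrogen oxalate F2. Its caesium salt is then subjected to radical deoxyhalogenation under photoredox catalysis (Ir[dF(CF3)ppy]2(dtbbpy)PF6, Cs2CO3, BrCCl3, blue LEDs). The C-d radical formed after double decarboxylation should take bromine on the equatorial face, away from the syn-axial cyclopentane carbon. This returns to the route at 13.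

Step 1. The Lewis acid may divert the furan into Friedel–Crafts conjugate addition or open the adduct toward the rearomatised furan, the adduct may cyclorevert, or facial selectivity at the quaternary centre may be low. Fallback, setting out from 1 and 2: the cycloaddition is run without any Lewis acid under high pressure (1.2–1.5 GPa, CH2Cl2, rt), which favours the compact cycloaddition transition state and suppresses cycloreversion. It gives 3 together with the enantiomer of the cycloadduct F3. Hydrogenation as in step 2 gives 4 together with the enantiomer of the keto ester F4, and the two are separated by preparative chromatography on a chiral phase. This returns to the route at 4.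

Further compounds
F1 | step 6 | 5-(bromomethyl)-7-methyl-10-oxatricyclo[5.2.1.0(2,6)]decane-2-carboxylic acid | OC(=O)[C@@]12CC[C@H](CBr)[C@@H]1[C@]1(C)CC[C@H]2O1
F2 | step 9 | hydrogen oxalate of hydroxy lactone 9 | BrC[C@H]1CC[C@@]23C(=O)O[C@@](C)(CC[C@H]2OC(=O)C(=O)O)[C@@H]13
F3 | step 1 | enantiomer of cycloadduct 3 | COC(=O)[C@]12CCC(=O)[C@H]1[C@@]1(C)C=C[C@@H]2O1
F4 | step 1 | enantiomer of keto ester 4 | COC(=O)[C@]12CCC(=O)[C@H]1[C@@]1(C)CC[C@@H]2O1
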